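**Slow start.** At 4.0 s, the first reading, the amber flask held 7 × 10⁻⁴ M of product, a mean rate of 0.175 mM s⁻¹, but between 34 s and 58 s it ran faster, at 0.817 mM s⁻¹.

| flask | starting material | partner | catalyst | time |
|---|---|---|---|---|
| amber | 0.120 M | 0.300 M | 0.00960 M |  |
| red | 0.180 M | 0.300 M | 0.00960 M |  |
| violet | 0.0400 M | 0.300 M | 0.0290 M | 100 s |

| run | time / s | [product] / M |
|---|---|---|
| amber run | 4.0 | 7 × 10⁻⁴ |
| amber run | 6.8 | 0.0010 |
| amber run | 12 | 0.0039 |
| amber run | 20 | 0.0081 |
| amber run | 34 | 0.0177 |
| amber run | 58 | 0.0373 |
| amber run | 100 | 0.0657 |
| red run | 4.0 | 2 × 10⁻⁴ |
| red run | 6.8 | 0.0017 |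
| red run | 12 | 0.0031 |
| red run | 20 | 0.0084 |
| red run | 34 | 0.0205 |
| red run | 58 | 0.0439 |
| red run | 100 | 0.0821 |

(each reading ± 6 × 10⁻⁴ M)

- apparent order in [starting material] of the starting rate, round the charge of the amber run (the rate where two percent of its starting material have turned into product) (one fixed amount of product, the same in the runs compared)
- product in the violet run at 100 s, as a share of the starting material charged

- Overall: starting material + partner -> product, with catalyst as catalyst.
- Constant volume, constant temperature.
- The analysis sees a species whether free or bound.
- An order is taken over about fifteen percent of the charge, up and down.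

**The lag.** The red run's late rate over the same interval was 0.975 mM s⁻¹. I drew each late line back to zero product, and it met the time axis at 12.3 s in amber and 13.0 s in red. That gap is smaller than one reading's scatter expressed as time, 0.735 s, so I took one mean value, 12.7 s. This is the lag (induction period), the time constant with which the rate climbs to its late value. I assumed that the share of the late rate reached at any time is one minus the exponential of minus time over lag.

**First round.** Two percent of amber's starting material is 2.40 mM. If product grows with the square of time and the lag is the same in both runs, the rate at fixed product follows the square root of the late rate. The late order across the two charges is 0.437, so the order at the mark is 0.219, half of it.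

**Second round.** But that law needs times well inside the lag, and it puts amber's mark at 8.62 s, not far short of the lag. I put that time back into the next term of the exponential, which moved the mark to 9.81 s in amber and 8.87 s in red. The rates there are 0.441 mM s⁻¹ and 0.491 mM s⁻¹, so the order is 0.269. This spans both charges, wider than the asked range, so it stayed rough.

**Violet flask.** The late rates belong to about 92.5 mM and 148 mM of starting material left. A saturation curve through both gives a Michaelis constant of 70.9 mM and a top rate of 1.44 mM s⁻¹. Scaled to violet's catalyst, the top rate is 4.36 mM s⁻¹, and the integrated curve over 87.3 s after the lag gives 99.2 %. But amber and red share one catalyst charge, so that scaling is untested, and I held this as a high estimate.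

**The flask.** The forecast gave 0.28 (0.1 to 0.55) and 90 % (72 % to 98 %), lower than my violet figure, reasoning that “Possible sublinear catalyst order or deactivation lowers this”. The flask gave an order of 0.21 and 97.0 % in the violet run.

    active catalyst + starting material ⇌ catalyst-substrate complex, settled at all times (20.90 M⁻¹)
    catalyst-substrate complex + partner → product + active catalyst + by-product (0.4200 M⁻¹ s⁻¹)
    starting material + partner + product → 2 product (0.1670 M⁻² s⁻¹)
    catalyst + partner → active catalyst + partner (0.2320 M⁻¹ s⁻¹)

At amber's two-percent mark the rate stood at 4.3 × 10⁻⁴ M s⁻¹, where the lag of 12.7 s had given 0.441 mM s⁻¹. In the red run, the same lag gave 0.491 mM s⁻¹ at that amount of product, and the flask's rate was 4.7 × 10⁻⁴ M s⁻¹. The lag's ratio of red to amber was 1.11, and the flask's was 1.1.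

(The readings were computed with constants of no real substance; the scatter is artificial.)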